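All runs are simulated with made-up constants, noise included.

Count the nucleophile before anything else, because in this reckoning of mine it sets how far the electrophile can go.

| flask | electrophile | nucleophile | remark | time |
|---|---|---|---|---|
| dawn | 0.45 M | 0.80 equiv | run made earlier |  |
| teal | 0.30 M | 0.800 equiv |  | 3.0 min |
| green | 0.30 M | 1.00 equiv |  | 3.0 min |

dawn run (percent of the electrophile charged)

| time / s | electrophile / % | target / % |
|---|---|---|
| 10.0 | 39 | 59 |
| 20.0 | 36 | 64 |
| 25.0 | 33 | 67 |
| 40.0 | 27 | 70 |
| 50.0 | 28 | 73 |
| 60.0 | 26 | 76 |

(readings scatter by 1.5 percentage points)

- part of the electrophile that has reacted at the end, teal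
- part of the electrophile that has reacted at the end, green
- what raising the equivalents of nucleophile from its lowest to its highest value here does to the part of the electrophile that has reacted (changes below 5 percentage points count as none) (it falls / it rises / no change)



At the last dawn reading, 26% of the electrophile stood beside 76% of target, so I read the loss as target and took one nucleophile per electrophile. My ceiling is therefore the equivalents of nucleophile read as a percentage of the electrophile charged, 80.0% for teal, where nucleophile is the limiting reagent.

Did teal have the time to reach its ceiling? A second-order law through the last dawn reading gave a clock: at c(electrophile) = 0.30 M, an equimolar flask halves in 14.5 s, a reading that carries the scatter. Late in teal, the electrophile sits near its excess of 20.0%, so I froze it and treated the nucleophile as pseudo-first-order, with a time constant of 72.4 s. The 3.0 min allowed is longer, and the second-order law put teal at 78.6%.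

What then holds green back? Its ceiling is 100%, with no excess to freeze, so I reckoned green by the clock: the electrophile left is the fraction 1/(1 + t/clock), which put green at 92.6%. That is 14 percentage points above teal, more than the margin of 5 points.

The forecast gave 78% (73% to 80.5%) for teal and 90% (83% to 95%) for green, lower than my green figure, and held that it rises, reasoning that “More nucleophile lifts the ceiling”.

Teal gave 78.9% and green 92.7%, so for the step up in nucleophile the answer was "it rises", a change of 14 points.

    electrophile + nucleophile → acid set free + target (k = 3.40 L mol⁻¹ s⁻¹)
    nucleophile + acid set free ⇌ protonated nucleophile, settled at all times (K = 70.0 L mol⁻¹)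

At 3.00 min, teal held 0.0827% of its charged nucleophile free. Left until 30.0 min, teal reached 80.0%, level with its ceiling of 80.0%. A further flask like teal, charged with 0.480 equiv of nucleophile, has a ceiling of 48.0% and gave 48.0%, with 52% of its electrophile still there.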